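**Retrosynthetic overview**

1. The target is the threo-(7R,8R) 8-O-4' neolignan (lignan numbering: ring A = 4-hydroxy-3,5-dimethoxyphenyl, bonded through C1 to the carbinol C7; C8 = aryloxy carbon; C9 = CH2OH; ring B = the 2,6-dimethoxy-4-propenylphenoxy ring). The last operations are reduction of a tert-butyl cinnamate to the E-allylic alcohol and desilylation at C9.
2. Key disconnection C1(ring A)–C7: unprotected 2,6-dimethoxyphenol, as its bromomagnesium phenolate, adds through its para carbon to the MgBr2 chelate of an (R)-2-aryloxy-3-silyloxypropanal. The C–C bond and the C7 carbinol form together, with no aryl halide and no phenol protecting group.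
3. Enabling features: in ring A the free C4–OH, flanked by OMe on C3 and C5, leaves C1 (para to the oxygen) as the only nucleophilic ring carbon of the phenolate. At C8 the ether oxygen, flanked by the two OMe groups of ring B, forms with the C7 carbonyl oxygen a five-membered magnesium chelate that relays the C8 configuration to C7 (threo).
4. The aldehyde comes from a Mitsunobu inversion that joins tert-butyl sinapate (Wittig from syringaldehyde) to the 3-O-TBDPS ether of methyl (S)-glycerate (chiral pool, sets C8 as R), followed by selective half-reduction of the methyl ester.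
5. No ring is formed in the route: rings A and B are bought as 2,6-dimethoxyphenol and syringaldehyde.

Key step: step 6

Remark (assumption): methyl (S)-2,2-dimethyl-1,3-dioxolane-4-carboxylate and tert-butyl (triphenylphosphoranylidene)acetate are taken as commercial. The (1R,2R) descriptor of the target corresponds to the threo series, which is the product expected from chelation-controlled addition to an (R)-2-aryloxy aldehyde.

**Route**

Step 1
Reactants: 1 syringaldehyde (4-hydroxy-3,5-dimethoxybenzaldehyde); 2 tert-butyl (triphenylphosphoranylidene)acetate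
Product: 3 tert-butyl (E)-3-(4-hydroxy-3,5-dimethoxyphenyl)prop-2-enoate (tert-butyl sinapate)
Conditions: toluene, 100 °C
Reagents that add atoms: none
Why: Wittig olefination with a stabilised ylide tolerates the free phenol and should give the E-alkene selectively.

Step 2
Reactants: 4 methyl (S)-2,2-dimethyl-1,3-dioxolane-4-carboxylate
Product: 5 methyl (S)-2,3-dihydroxypropanoate
Conditions: AcOH/H2O (4:1), 40 °C
Reagents that add atoms: none
Why: Acid-catalysed acetal hydrolysis should free the 1,2-diol without touching the methyl ester or the stereocentre, which takes no part in the reaction.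

Step 3
Reactants: 5 methyl (S)-2,3-dihydroxypropanoate
Product: 6 methyl (S)-3-[(tert-butyldiphenylsilyl)oxy]-2-hydroxypropanoate
Conditions: TBDPSCl, imidazole, CH2Cl2, 0 °C
Reagents that add atoms: tert-butyl(chloro)diphenylsilane (TBDPSCl), CC(C)(C)[Si](Cl)(c1ccccc1)c1ccccc1
Why: Silyl ether formation with the bulky chlorosilane should occur selectively at the primary hydroxyl, leaving the secondary α-hydroxy ester OH free for the next step.

Step 4
Reactants: 3 tert-butyl sinapate; 6 methyl (S)-3-[(tert-butyldiphenylsilyl)oxy]-2-hydroxypropanoate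
Product: 7 methyl (R)-2-{4-[(E)-3-tert-butoxy-3-oxoprop-1-enyl]-2,6-dimethoxyphenoxy}-3-[(tert-butyldiphenylsilyl)oxy]propanoate
Conditions: PPh3, DIAD, THF, 0 °C → rt
Reagents that add atoms: none
Why: Mitsunobu etherification, in which the acidic phenol displaces the oxyphosphonium of the activated α-hydroxy ester by SN2, so that the future C8 is set as R by inversion of the S alcohol.

Step 5
Reactants: 7 methyl (R)-2-aryloxy-3-silyloxypropanoate
Product: 8 tert-butyl (E)-3-[4-({(R)-1-[(tert-butyldiphenylsilyl)oxy]-3-oxopropan-2-yl}oxy)-3,5-dimethoxyphenyl]prop-2-enoate (the (R)-2-aryloxy aldehyde, used crude)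
Conditions: iBu2AlH (1.1 equiv), CH2Cl2, −78 °C; MeOH, then aq. KNaC4H4O6
Reagents that add atoms: none
Why: Partial ester reduction with iBu2AlH, in which the α-aryloxy methyl ester gives a chelated tetrahedral aluminium hemiacetal that survives at −78 °C and collapses to the aldehyde on work-up, while the hindered, conjugated tert-butyl ester should not react with one equivalent at this temperature and C8 is untouched.

Step 6
Reactants: 8 (R)-2-aryloxy-3-silyloxypropanal; 9 2,6-dimethoxyphenol
Product: 12 tert-butyl (E)-3-[4-({(1R,2R)-3-[(tert-butyldiphenylsilyl)oxy]-1-hydroxy-1-(4-hydroxy-3,5-dimethoxyphenyl)propan-2-yl}oxy)-3,5-dimethoxyphenyl]prop-2-enoate (threo adduct), via bromomagnesium 2,6-dimethoxyphenolate 10 (not isolated), via dienone adduct 11 (not isolated)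
Conditions: 9 (3 equiv), EtMgBr (2.9 equiv), Et2O/CH2Cl2, 0 °C; then 8 premixed with MgBr2·OEt2 (1.5 equiv), CH2Cl2, −40 → −10 °C; aq. NaH2PO4/Na2HPO4 (pH 7)
Reagents that add atoms: none
Why: Proposed new method: a chelation-controlled, para-selective hydroxyalkylation of an unprotected magnesium phenolate, whose closest known relatives are the ortho-hydroxyalkylation of bromomagnesium phenolates (ArOMgBr) with chiral α-alkoxy aldehydes and the base-mediated para-hydroxyalkylation of 2,6-disubstituted phenols with activated aldehydes such as glyoxylic acid. MgBr2 is expected to bind aldehyde 8 through the C7 carbonyl oxygen and the C8 ether oxygen, supported by a flanking methoxy oxygen of ring B, which holds the C7=O and C8–O bonds syn-periplanar and raises the electrophilicity of C7; phenolate 10 then attacks through its para carbon to give the cross-conjugated dienone 11, which tautomerises irreversibly to the aromatic phenolate of 12. No ring is closed in this step. The new C7 stereocentre is controlled by the C8 stereocentre through the chelate, because the aryl carbon should approach the Re face of C7, the face that carries the C8 hydrogen and lies opposite the CH2OTBDPS arm, which gives the 7R,8R (threo) isomer. The step needs C- over O-attack (O-attack only gives a reversible hemiacetal), para regioselectivity (secured by the two ortho methoxy groups of 9, which leave only this carbon conjugated with the phenolate oxygen), mono-addition (the product alkoxide should not ionise to a quinone methide below 0 °C) and retention at C8 (no amine base, a weakly basic phenolate, low temperature and a bulky silyl ether that also suppresses chelation through the C9 oxygen).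

Step 7
Reactants: 12 threo adduct
Product: 13 (1R,2R)-3-[(tert-butyldiphenylsilyl)oxy]-1-(4-hydroxy-3,5-dimethoxyphenyl)-2-{4-[(E)-3-hydroxyprop-1-enyl]-2,6-dimethoxyphenoxy}propan-1-ol
Conditions: iBu2AlH (6 equiv), THF/CH2Cl2, −78 → −20 °C; aq. KNaC4H4O6
Reagents that add atoms: none
Why: Ester reduction with excess iBu2AlH should convert the α,β-unsaturated tert-butyl ester into the allylic alcohol by 1,2-reduction with the E geometry retained, the phenol and the C7 hydroxyl being held as aluminium alkoxides and both stereocentres left untouched.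

Step 8
Reactants: 13 C9 silyl ether
Product: 14 (1R,2R)-1-(4-hydroxy-3,5-dimethoxyphenyl)-2-{4-[(E)-3-hydroxyprop-1-enyl]-2,6-dimethoxyphenoxy}propane-1,3-diol (target)
Conditions: Bu4NF, AcOH (1:1), THF, 0 °C → rt
Reagents that add atoms: none
Why: Fluoride-mediated silyl ether cleavage, buffered with AcOH so that the 4-hydroxybenzylic C7 carbinol is not held as a phenolate that could epimerise through a quinone methide, should release the C9 hydroxyl and give the target.

**Compound list**

1 | syringaldehyde (4-hydroxy-3,5-dimethoxybenzaldehyde) | COc1cc(C=O)cc(OC)c1O | starting material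
2 | tert-butyl (triphenylphosphoranylidene)acetate | CC(C)(C)OC(=O)C=P(c1ccccc1)(c1ccccc1)c1ccccc1 | starting material
3 | tert-butyl (E)-3-(4-hydroxy-3,5-dimethoxyphenyl)prop-2-enoate | COc1cc(/C=C/C(=O)OC(C)(C)C)cc(OC)c1O | intermediate
4 | methyl (S)-2,2-dimethyl-1,3-dioxolane-4-carboxylate | COC(=O)[C@@H]1COC(C)(C)O1 | starting material
5 | methyl (S)-2,3-dihydroxypropanoate | COC(=O)[C@@H](O)CO | intermediate
6 | methyl (S)-3-[(tert-butyldiphenylsilyl)oxy]-2-hydroxypropanoate | COC(=O)[C@@H](O)CO[Si](c1ccccc1)(c1ccccc1)C(C)(C)C | intermediate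
7 | methyl (R)-2-{4-[(E)-3-tert-butoxy-3-oxoprop-1-enyl]-2,6-dimethoxyphenoxy}-3-[(tert-butyldiphenylsilyl)oxy]propanoate | COC(=O)[C@H](Oc1c(OC)cc(/C=C/C(=O)OC(C)(C)C)cc1OC)CO[Si](c1ccccc1)(c1ccccc1)C(C)(C)C | intermediate
8 | tert-butyl (E)-3-[4-({(R)-1-[(tert-butyldiphenylsilyl)oxy]-3-oxopropan-2-yl}oxy)-3,5-dimethoxyphenyl]prop-2-enoate | O=C[C@H](Oc1c(OC)cc(/C=C/C(=O)OC(C)(C)C)cc1OC)CO[Si](c1ccccc1)(c1ccccc1)C(C)(C)C | intermediate
9 | 2,6-dimethoxyphenol | COc1cccc(OC)c1O | starting material
10 | bromomagnesium 2,6-dimethoxyphenolate (not isolated) | COc1cccc(OC)c1O[Mg]Br | intermediate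
11 | dienone adduct, the bromomagnesium alkoxide of tert-butyl (E)-3-[4-({(1R,2R)-3-[(tert-butyldiphenylsilyl)oxy]-1-hydroxy-1-(3,5-dimethoxy-4-oxocyclohexa-2,5-dien-1-yl)propan-2-yl}oxy)-3,5-dimethoxyphenyl]prop-2-enoate (not isolated) | COC1=CC(C=C(OC)C1=O)[C@@H](O[Mg]Br)[C@@H](CO[Si](c1ccccc1)(c1ccccc1)C(C)(C)C)Oc1c(OC)cc(/C=C/C(=O)OC(C)(C)C)cc1OC | intermediate
12 | tert-butyl (E)-3-[4-({(1R,2R)-3-[(tert-butyldiphenylsilyl)oxy]-1-hydroxy-1-(4-hydroxy-3,5-dimethoxyphenyl)propan-2-yl}oxy)-3,5-dimethoxyphenyl]prop-2-enoate | COc1cc([C@@H](O)[C@@H](CO[Si](c2ccccc2)(c2ccccc2)C(C)(C)C)Oc2c(OC)cc(/C=C/C(=O)OC(C)(C)C)cc2OC)cc(OC)c1O | intermediate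
13 | (1R,2R)-3-[(tert-butyldiphenylsilyl)oxy]-1-(4-hydroxy-3,5-dimethoxyphenyl)-2-{4-[(E)-3-hydroxyprop-1-enyl]-2,6-dimethoxyphenoxy}propan-1-ol | COc1cc([C@@H](O)[C@@H](CO[Si](c2ccccc2)(c2ccccc2)C(C)(C)C)Oc2c(OC)cc(/C=C/CO)cc2OC)cc(OC)c1O | intermediate
14 | (1R,2R)-1-(4-hydroxy-3,5-dimethoxyphenyl)-2-{4-[(E)-3-hydroxyprop-1-enyl]-2,6-dimethoxyphenoxy}propane-1,3-diol | COc1cc([C@@H](O)[C@@H](CO)Oc2c(OC)cc(/C=C/CO)cc2OC)cc(OC)c1O | target

**Step count and risks**

Total step count: 8. Longest linear sequence: 7 steps (steps 2 to 8, from compound 4).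

Steps most likely to fail:

1. Step 6 (Proposed new method). The aggregated phenolate may react only slowly at its para carbon, attack may occur on a non-chelated aldehyde with poor facial selectivity, or the aldehyde may slowly enolise and lose its C8 configuration. The fallback uses known chemistry, sets out from compound 8 and comes back at compound 12; it forms the C1–C7 bond by a Grignard addition and sets C7 afterwards by ketone reduction. Commercial 4-bromo-2,6-dimethoxyphenol is silylated (TBSCl, imidazole, CH2Cl2) to (4-bromo-2,6-dimethoxyphenoxy)(tert-butyl)dimethylsilane F1. Mg turnings in THF convert it into [4-(tert-butyldimethylsilyloxy)-3,5-dimethoxyphenyl]magnesium bromide F2, which is added to aldehyde 8 at −78 °C to give the secondary alcohol F3 as a mixture of C7 epimers. Oxidation with Dess–Martin periodinane (NaHCO3, CH2Cl2) should give the aryl ketone F4. Reduction with LiBH(s-Bu)3 in THF at −78 °C under Felkin–Anh (non-chelation) control, the threo-selective mode for α-aryloxy ketones, should give the (1R,2R)-alcohol F5. Selective cleavage of the phenolic silyl ether (KHF2, MeOH, rt) returns to compound 12.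

2. Step 5. Over-reduction to the primary alcohol, competing reduction of the tert-butyl ester, or epimerisation of the α-aryloxy aldehyde during handling may occur. The fallback sets out from compound 7 and comes back at compound 8, going through the alcohol oxidation level instead of stopping a hydride reduction halfway. NaBH4 (THF/MeOH, 0 °C) reduces only the activated α-aryloxy methyl ester to tert-butyl (E)-3-[4-({(2S)-1-[(tert-butyldiphenylsilyl)oxy]-3-hydroxypropan-2-yl}oxy)-3,5-dimethoxyphenyl]prop-2-enoate F6 (short reaction time at 0 °C, to keep O-to-O silyl migration, which would erode the C8 configuration, slow). Dess–Martin oxidation (NaHCO3, CH2Cl2, 0 °C) then gives compound 8.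

3. Step 4. The di-ortho-substituted phenol may couple slowly, with competing elimination of the activated alcohol or alkylation of the reduced azodicarboxylate. The fallback sets out from compound 6 and comes back at compound 7, replacing the redox condensation by an SN2 displacement of a sulfonate. Compound 6 is converted (Tf2O, 2,6-lutidine, CH2Cl2, −78 °C) into methyl (S)-3-[(tert-butyldiphenylsilyl)oxy]-2-(trifluoromethylsulfonyloxy)propanoate F7, which is displaced with inversion by the phenolate of 3 (K2CO3, MeCN, −20 → 0 °C) to give compound 7.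

**Further compounds**

F1 | step 6 | (4-bromo-2,6-dimethoxyphenoxy)(tert-butyl)dimethylsilane | COc1cc(Br)cc(OC)c1O[Si](C)(C)C(C)(C)C
F2 | step 6 | [4-(tert-butyldimethylsilyloxy)-3,5-dimethoxyphenyl]magnesium bromide | COc1cc([Mg]Br)cc(OC)c1O[Si](C)(C)C(C)(C)C
F3 | step 6 | tert-butyl (E)-3-[4-({(2R)-1-[4-(tert-butyldimethylsilyloxy)-3,5-dimethoxyphenyl]-3-[(tert-butyldiphenylsilyl)oxy]-1-hydroxypropan-2-yl}oxy)-3,5-dimethoxyphenyl]prop-2-enoate, mixture of C1 epimers | COc1cc(C(O)[C@@H](CO[Si](c2ccccc2)(c2ccccc2)C(C)(C)C)Oc2c(OC)cc(/C=C/C(=O)OC(C)(C)C)cc2OC)cc(OC)c1O[Si](C)(C)C(C)(C)C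
F4 | step 6 | tert-butyl (E)-3-[4-({(R)-1-[4-(tert-butyldimethylsilyloxy)-3,5-dimethoxyphenyl]-3-[(tert-butyldiphenylsilyl)oxy]-1-oxopropan-2-yl}oxy)-3,5-dimethoxyphenyl]prop-2-enoate | COc1cc(C(=O)[C@@H](CO[Si](c2ccccc2)(c2ccccc2)C(C)(C)C)Oc2c(OC)cc(/C=C/C(=O)OC(C)(C)C)cc2OC)cc(OC)c1O[Si](C)(C)C(C)(C)C
F5 | step 6 | tert-butyl (E)-3-[4-({(1R,2R)-1-[4-(tert-butyldimethylsilyloxy)-3,5-dimethoxyphenyl]-3-[(tert-butyldiphenylsilyl)oxy]-1-hydroxypropan-2-yl}oxy)-3,5-dimethoxyphenyl]prop-2-enoate | COc1cc([C@@H](O)[C@@H](CO[Si](c2ccccc2)(c2ccccc2)C(C)(C)C)Oc2c(OC)cc(/C=C/C(=O)OC(C)(C)C)cc2OC)cc(OC)c1O[Si](C)(C)C(C)(C)C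
F6 | step 5 | tert-butyl (E)-3-[4-({(2S)-1-[(tert-butyldiphenylsilyl)oxy]-3-hydroxypropan-2-yl}oxy)-3,5-dimethoxyphenyl]prop-2-enoate | OC[C@H](Oc1c(OC)cc(/C=C/C(=O)OC(C)(C)C)cc1OC)CO[Si](c1ccccc1)(c1ccccc1)C(C)(C)C
F7 | step 4 | methyl (S)-3-[(tert-butyldiphenylsilyl)oxy]-2-(trifluoromethylsulfonyloxy)propanoate | COC(=O)[C@@H](OS(=O)(=O)C(F)(F)F)CO[Si](c1ccccc1)(c1ccccc1)C(C)(C)C
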